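## Structural features

The target is a serrulatane-type diterpenoid acid. It is a tetralin in which aromatic ring A (C4a, C5–C8, C8a) is fused to saturated ring B (C1–C4), with a branched seven-carbon chain on C1. Ring A carries hydroxyls on C5 and C6 and a carboxyl on C7, so C5–C7 form a 2,3-dihydroxybenzoic acid. This unit is oxidation-prone and strongly chelating, so it is the fragile part and is best carried as its dimethyl ether, without the carboxyl, until the end. Ring B holds C1 (S) and C4 (R) in a 1,4-trans relationship, the C4 methyl lying peri to the C5 oxygen. C1 is bonded directly to the chain stereocentre C11 (S), the only vicinal stereo pair. C11 bears the hydroxymethyl C20 and the tether C12–C13–C14, which ends at C15 (S) with a methyl and the second hydroxymethyl C16. The difficulties are the joint control of C4, C1 and C11 at the ring–chain junction, and C15, which is insulated from C11 by three methylenes and cannot be set by relay from the core. The key step uses the fact that C14–C15–C16–OH is allyl alcohol with a methyl on its internal carbon: catalyst-controlled methylalumination sets C15, and the new C14–metal bond is coupled to a C13 alkenyl iodide; the temporary C12=C13 alkene is hydrogenated later.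

## Logic of the disconnections

**27 to 26.** The two aryl O–CH3 bonds (C5, C6) and the two O–Si bonds (C16, C20) are cut last. This keeps the air-sensitive catechol acid masked through all organometallic steps. The forward step needs a reagent that cleaves aryl methyl and silyl ethers without substituting the primary C–O bonds.

**26 to 24 (through 25).** The C7–carboxyl bond is cut. C7–H is the only aromatic hydrogen ortho to an alkoxy group, so lithiation is regiodefined. A carboxyl present earlier would also weaken the C6 oxygen as a donor in the ring-forming and cation steps. The forward step demands the absence of O–H groups and of benzyl ethers.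

**24 to 23 to 22.** These are functional-group changes only: O–Si bonds, then the C12=C13 π bond and the C20 O–benzyl bond. One hydrogenation removes both the coupling handle and the benzyl group. It must not move the double bond toward the allylic centre C11.

**22 to 18, 19 and 20 (through 21).** C13–C14 and C15–CH3 are cut. This removes the remote stereocentre together with three chain carbons and leaves a core fragment ending in a C13–iodine bond. C15 is then set on a three-carbon unit by the catalyst alone. The forward step needs enantioface selection on 19, methyl delivery to the internal carbon, and an alkyl–alkenyl coupling that preserves C11.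

**18 to 17 to 16 to 15.** C12=C13 is cut (one-carbon iodo-olefination), then the oxidation level at C12 is adjusted and the N-acyl bond to the auxiliary restored. The demand is that the α-branched, β-alkoxy aldehyde 17 is handled without epimerisation at C11.

**15 to 9 and 13 (through 14).** The C1–C11 bond is cut at the junction of ring and chain. The C1 cation from 9 is stabilised by the para oxygen on C6, and the enolate from 13 brings C11, C12 and C20 at the right oxidation levels. Two stereocentres form at once, so the forward step needs facial control on both partners: the auxiliary for C11, the ring conformation for C1.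

**13 to 10 and 11 (through 12); 9 to 8 to 7.** The N-acyl bond, and the C1–O bonds down to the ketone, are cut. These are routine changes; the C1 configuration in 8 and 9 is immaterial because it is erased on ionisation.

**7 to 6.** C1–C8a is cut (ring B). C8a is the only free position ortho to the side chain and is para to the C6 methoxyl, so the acylation is regiodefined.

**6 to 5 to 3 (through 4).** One carbon is removed between C3 and the carboxyl carbon. This gives a β-aryl ester whose stereocentre can be made by conjugate addition. The homologation must not touch C4.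

**3 to 1 and 2.** C4–C4a is cut. Conjugate arylation of a crotonate sets C4 by catalyst control from two simple achiral materials.

## Other disconnections considered

**Alternative 1:** The cut runs through ring A: C7–C8 and C4a–C8a are broken, which unravels both rings to the alkynyl pyrone A2. In A2 the pyrone C6, C5, C4 and C3 become C4a, C5, C6 and C7, C1–C4 form the tether, and C1 carries a terminal alkyne (C8a, C8). On heating, the alkyne would add across pyrone C3/C6, and the bridged adduct would aromatise by decarboxylative cycloreversion to the ester A1.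
- In favour: ring A is formed with the C7 carboxyl and both oxygens in place, with regiochemistry fixed by the tether. On this point the alternative is better than the chosen plan, which spends steps 14 and 15 on it.
- Against: all four stereocentres must be set in open-chain A2. C1 is a propargylic centre beside C11. C4 sits next to the pyrone, where its hydrogen is vinylogously activated and could epimerise at the temperature an unactivated alkyne needs. The tetrasubstituted pyrone itself costs several steps.
- Comparison: structurally it solves the arene better and the stereocentres worse. Mechanistically it is an uncatalysed thermal cascade, against a catalytic sequence whose two halves can be tuned separately. In step economy the late saving is probably outweighed by the route to A2, and C15 would still need a reaction like step 12. It therefore replaces the core construction rather than the key step.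

**Alternative 2:** C14–C15 and C11–C12 are cut, leading to the diene A5 and methyl 2-diazobut-3-enoate A4. With a chiral dirhodium tetracarboxylate, the vinylcarbenoid from A4 would cyclopropanate the less hindered C15=C16 alkene of A5. The cis-divinylcyclopropane would then undergo Cope rearrangement through a boat transition state to the cycloheptadiene A3, whose C16=C20 alkene is a masked pair of hydroxymethyl groups.
- In favour: C11 and C15 are set in one catalytic step, with their relative configuration fixed by a concerted process. This reaction class usually gives high enantioselectivity. On both counts it is equal to or better than the chosen key step, which sets one centre.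
- Against: the ester on C14 is a carbon the target lacks and must be excised after the C13=C14 alkene is dealt with. The ring alkene must be cleaved oxidatively beside an electron-rich dimethoxyarene. The trans-disubstituted alkenes of A5 are slow partners for such carbenoids. The catalyst must act in a matched sense with the existing C1 centre next to C11.
- Comparison: it is better on the number of centres per step and worse on structural fit, because it adds an extra carbon and needs two alkenes differentiated. In step economy the operations after A3 (cleavage, reduction, decarboxylation, saturation, protection) are likely to exceed the four steps after 22. A5 would still need the C1 chemistry of step 8.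

**Alternative 3:** C1–C8a is cut, giving the lactone-fused cyclopropane A7 with the arene tethered through C2–C4. A Lewis acid on the lactone/ester pair would let C8a (para to the C6 methoxyl) attack C1 from the rear. C1–C12 would break with inversion and ring B would close (6-exo) to the lactone A6.
- In favour: C1 and C11 come stereospecifically from the cyclopropane, so the 1,4-trans relationship rests on reagent control at both ends. On this point it is better than step 8, where C1 depends on induction from C4. No free benzylic cation is formed, and the lactone keeps C20 distinct from C12/C13.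
- Against: C1 of A7 bears only an alkyl donor, so ring opening may drift toward ionisation or elimination. Asymmetric intramolecular cyclopropanation of allyl diazomalonates is variable. The ester on C12 must be removed. The lactone must still be elaborated to attach C14–C16.
- Comparison: it competes with the preparation of 18, not with step 12; C15 would still need the carboalumination or a chiral-pool fragment. It is equal or better on control of C1, and worse on step count (diazo transfer, cyclopropanation, opening, dealkoxycarbonylation, lactone elaboration).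

Key step: step 12

Remark on the chemistry (assumption): the sense of induction of (S)-BINAP in the rhodium-catalysed arylation of the crotonate (giving 4R) and of (−)-(NMI)2ZrCl2 in the methylalumination (giving 15S) is taken from the behaviour of close analogues; if either is opposite in practice, the antipodal ligand or zirconocene is used.

## Route

Step 1
Reactants: 1 2,3-dimethoxyphenylboronic acid; 2 methyl (E)-but-2-enoate (methyl crotonate)
Product: 3 methyl (3R)-3-(2,3-dimethoxyphenyl)butanoate
Conditions: 1 (2.5 equiv), Rh(acac)(C2H4)2 (3 mol %), (S)-BINAP (3.3 mol %), 1,4-dioxane/H2O (10:1), 100 °C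
Reagents that add atoms: none
Why: Hayashi–Miyaura asymmetric 1,4-addition: the aryl–rhodium/BINAP species inserts the crotonate and the oxa-π-allyl is protonated by water; the ligand selects the alkene face and so sets C4 (R); excess 1 compensates for protodeboronation of the ortho-substituted boronic acid.

Step 2
Reactants: 3 methyl (3R)-3-(2,3-dimethoxyphenyl)butanoate
Product: 5 ethyl (4R)-4-(2,3-dimethoxyphenyl)pentanoate, via lithium ynolate 4 (not isolated)
Conditions: CH2Br2, lithium 2,2,6,6-tetramethylpiperidide, THF, −78 °C; LiN(SiMe3)2; n-BuLi, −78 → 23 °C; then HCl/EtOH, 0 °C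
Reagents that add atoms: dibromomethane, BrCBr; ethanol, CCO
Why: Kowalski ester homologation: dibromomethyllithium adds to the ester, the dibromoketone enolate undergoes bromine–lithium exchange and 1,2-shift to ynolate 4, and acidic ethanol traps the derived ketene as 5; C4 is not α to the carbonyl and is untouched, and any aryl lithiation is reversed on quench.

Step 3
Reactants: 5 ethyl (4R)-4-(2,3-dimethoxyphenyl)pentanoate
Product: 6 (4R)-4-(2,3-dimethoxyphenyl)pentanoic acid
Conditions: LiOH, THF/H2O, 23 °C; then aq. HCl
Reagents that add atoms: lithium hydroxide, [Li+].[OH-]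
Why: Ester saponification; no stereocentre is adjacent to the carbonyl.

Step 4
Reactants: 6 (4R)-4-(2,3-dimethoxyphenyl)pentanoic acid
Product: 7 (4R)-5,6-dimethoxy-4-methyl-3,4-dihydronaphthalen-1(2H)-one
Conditions: P2O5/MeSO3H (1:10 w/w), 23 °C
Reagents that add atoms: none
Why: Intramolecular Friedel–Crafts acylation closes ring B at C8a, the only free position ortho to the chain and para to the C6 methoxyl; the C4 centre is not involved.

Step 5
Reactants: 7 (4R)-5,6-dimethoxy-4-methyl-3,4-dihydronaphthalen-1(2H)-one
Product: 8 (4R)-5,6-dimethoxy-4-methyl-1,2,3,4-tetrahydronaphthalen-1-ol (mixture of C1 epimers)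
Conditions: NaBH4, MeOH, 0 °C
Reagents that add atoms: none
Why: Hydride reduction of the aryl ketone; the new carbinol centre need not be controlled because C1 is ionised in step 8.

Step 6
Reactants: 8 (4R)-5,6-dimethoxy-4-methyl-1,2,3,4-tetrahydronaphthalen-1-ol (mixture of C1 epimers)
Product: 9 (4R)-5,6-dimethoxy-4-methyl-1,2,3,4-tetrahydronaphthalen-1-yl acetate (mixture of C1 epimers)
Conditions: Ac2O, pyridine, DMAP (cat.), CH2Cl2, 0 → 23 °C; used without chromatography
Reagents that add atoms: acetic anhydride, CC(=O)OC(C)=O
Why: Acylation gives an ionisable benzylic leaving group; the para-alkoxybenzylic acetate is kept away from acid and silica to avoid premature ionisation.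

Step 7
Reactants: 10 3-(benzyloxy)propanoic acid; 11 (4S)-4-benzyloxazolidin-2-one
Product: 13 (4S)-4-benzyl-3-[3-(benzyloxy)propanoyl]oxazolidin-2-one, via mixed pivalic anhydride 12 (not isolated)
Conditions: pivaloyl chloride, Et3N, THF, −20 °C; then LiCl, 11, −20 → 23 °C
Reagents that add atoms: none
Why: N-acylation of the oxazolidinone through the mixed anhydride, which is attacked at the less hindered carbonyl; LiCl activates the oxazolidinone under mild base.

Step 8
Reactants: 9 (4R)-5,6-dimethoxy-4-methyl-1,2,3,4-tetrahydronaphthalen-1-yl acetate (mixture of C1 epimers); 13 (4S)-4-benzyl-3-[3-(benzyloxy)propanoyl]oxazolidin-2-one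
Product: 15 (4S)-4-benzyl-3-{(2S)-3-(benzyloxy)-2-[(1S,4R)-5,6-dimethoxy-4-methyl-1,2,3,4-tetrahydronaphthalen-1-yl]propanoyl}oxazolidin-2-one, via chlorotitanium enolate 14 (not isolated)
Conditions: 13 (1.3 equiv), TiCl4 (1.4 equiv), i-Pr2NEt (1.5 equiv), CH2Cl2, −78 → 0 °C; then 9 (1.0 equiv), TiCl4 (1.0 equiv), −78 → −30 °C
Reagents that add atoms: none
Why: SN1-type alkylation of a chelated (Z)-titanium enolate of an N-acyl oxazolidinone by a benzylic cation: the enolate reacts on the face away from the auxiliary benzyl group, which sets C11 (S in 15); the cation (stabilised by the C6 methoxyl) holds its C4 methyl pseudo-axial because of peri strain with the C5 methoxyl and is attacked axially anti to it, which sets C1 (S) trans to C4.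

Step 9
Reactants: 15 (4S)-4-benzyl-3-{(2S)-3-(benzyloxy)-2-[(1S,4R)-5,6-dimethoxy-4-methyl-1,2,3,4-tetrahydronaphthalen-1-yl]propanoyl}oxazolidin-2-one
Product: 16 (2R)-3-(benzyloxy)-2-[(1S,4R)-5,6-dimethoxy-4-methyl-1,2,3,4-tetrahydronaphthalen-1-yl]propan-1-ol
Conditions: LiBH4, MeOH (1.1 equiv), Et2O, 0 °C
Reagents that add atoms: none
Why: Reductive removal of the auxiliary at the exocyclic imide carbonyl gives the C12 primary alcohol and returns 11; the stable alcohol allows purification of the diastereomer before the sensitive aldehyde (the descriptor at C11 changes by priority only).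

Step 10
Reactants: 16 (2R)-3-(benzyloxy)-2-[(1S,4R)-5,6-dimethoxy-4-methyl-1,2,3,4-tetrahydronaphthalen-1-yl]propan-1-ol
Product: 17 (2S)-3-(benzyloxy)-2-[(1S,4R)-5,6-dimethoxy-4-methyl-1,2,3,4-tetrahydronaphthalen-1-yl]propanal
Conditions: Dess–Martin periodinane, NaHCO3, CH2Cl2, 0 → 23 °C; crude aldehyde used at once
Reagents that add atoms: none
Why: Buffered Dess–Martin oxidation is neutral and fast, which limits epimerisation at C11 and loss of benzyl alcohol from the β-alkoxy aldehyde.

Step 11
Reactants: 17 (2S)-3-(benzyloxy)-2-[(1S,4R)-5,6-dimethoxy-4-methyl-1,2,3,4-tetrahydronaphthalen-1-yl]propanal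
Product: 18 (1S,4R)-1-[(2R,3E)-1-(benzyloxy)-4-iodobut-3-en-2-yl]-5,6-dimethoxy-4-methyl-1,2,3,4-tetrahydronaphthalene
Conditions: CrCl2 (8 equiv), CHI3 (3 equiv), THF/1,4-dioxane (1:6), 0 → 23 °C, dark
Reagents that add atoms: iodoform, IC(I)I
Why: Takai iodo-olefination: the geminal dichromium species from iodoform and divalent chromium adds to the aldehyde and eliminates anti to give the (E)-alkenyl iodide under non-basic conditions that spare C11; the descriptor at C11 changes to R only because the iodoalkenyl group now ranks below C20, and any Z isomer is harmless since the alkene is hydrogenated in step 13.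

Step 12
Reactants: 18 (1S,4R)-1-[(2R,3E)-1-(benzyloxy)-4-iodobut-3-en-2-yl]-5,6-dimethoxy-4-methyl-1,2,3,4-tetrahydronaphthalene; 19 prop-2-en-1-ol (allyl alcohol); 20 trimethylaluminium
Product: 22 (2S,4E,6S)-7-(benzyloxy)-6-[(1S,4R)-5,6-dimethoxy-4-methyl-1,2,3,4-tetrahydronaphthalen-1-yl]-2-methylhept-4-en-1-ol, via alkylalane 21 (not isolated)
Conditions: 19 (3 equiv), Me3Al (7.5 equiv), (MeAlO)n (3 equiv), (−)-bis(1-neomenthylindenyl)zirconium dichloride [(−)-(NMI)2ZrCl2] (5 mol % on 19), CH2Cl2, 0 → 23 °C; volatiles removed in vacuo; Zn(OTf)2 (3 equiv), DMF, 70 °C; then 18 (1 equiv), PdCl2(DPEphos) (5 mol %), i-Bu2AlH (10 mol %), 23 → 50 °C; aq. HCl work-up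
Reagents that add atoms: none
Why: Trimethylaluminium first converts 19 into its dimethylaluminium alkoxide, and a cationic methylzirconocene (from the zirconium dichloride, 20 and methylaluminoxane) adds Zr–CH3 syn across the alkene, methyl to internal C15 and metal to terminal C14, after which Zr/Al exchange releases alkylalane 21 and regenerates the catalyst. After excess 20 is evaporated, Zn(OTf)2 in DMF transfers the C14 alkyl group to zinc, zerovalent palladium (from PdCl2(DPEphos) and i-Bu2AlH) inserts into the C13–iodine bond of 18 with retention of the E geometry, and transmetalation and reductive elimination form C13–C14. The closest known reaction type is the zirconium-catalysed asymmetric carboalumination of terminal alkenes run in one flask with Negishi coupling of the alkylalane to alkenyl halides, which is established for allyl alcohol itself. No ring is closed. The one new stereocentre, C15, is controlled only by enantioface selection of the chiral zirconocene, the (−)-enantiomer being expected to give 15S; 18 enters after C15 exists and cannot interfere. Regioselectivity follows from the preference of the metal for the unhindered terminus. Alkyl rather than methyl transfer is favoured by removing excess 20 before coupling, and the wide-bite-angle DPEphos ligand should suppress β-hydride elimination of the alkylpalladium intermediate. The allylic C11 centre of 18 is not acidic and should pass unchanged.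

Step 13
Reactants: 22 (2S,4E,6S)-7-(benzyloxy)-6-[(1S,4R)-5,6-dimethoxy-4-methyl-1,2,3,4-tetrahydronaphthalen-1-yl]-2-methylhept-4-en-1-ol
Product: 23 (2S,6S)-2-[(1S,4R)-5,6-dimethoxy-4-methyl-1,2,3,4-tetrahydronaphthalen-1-yl]-6-methylheptane-1,7-diol
Conditions: H2 (1 atm), 5% Pt/C, EtOAc, 23 °C; then 20% Pd(OH)2/C and EtOH added, H2 (1 atm), 23 °C
Reagents that add atoms: none
Why: Heterogeneous hydrogenation: platinum saturates the disubstituted C12=C13 alkene with little double-bond migration, so the allylic C11 centre should be preserved; Pd(OH)2 then hydrogenolyses the C20 benzyl ether, and the aryl methyl ethers and the arene are inert.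

Step 14
Reactants: 23 (2S,6S)-2-[(1S,4R)-5,6-dimethoxy-4-methyl-1,2,3,4-tetrahydronaphthalen-1-yl]-6-methylheptane-1,7-diol
Product: 24 (1S,4R)-1-[(2S,6S)-1,7-bis(tert-butyldimethylsilyloxy)-6-methylheptan-2-yl]-5,6-dimethoxy-4-methyl-1,2,3,4-tetrahydronaphthalene
Conditions: TBSCl (2.5 equiv), imidazole (5 equiv), DMF, 23 °C
Reagents that add atoms: tert-butyldimethylsilyl chloride, C[Si](C)(Cl)C(C)(C)C
Why: Silylation of both primary alcohols removes acidic O–H before the organolithium step; the silyl ethers tolerate butyllithium and fall off in the last step.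

Step 15
Reactants: 24 (1S,4R)-1-[(2S,6S)-1,7-bis(tert-butyldimethylsilyloxy)-6-methylheptan-2-yl]-5,6-dimethoxy-4-methyl-1,2,3,4-tetrahydronaphthalene
Product: 26 (5R,8S)-8-[(2S,6S)-1,7-bis(tert-butyldimethylsilyloxy)-6-methylheptan-2-yl]-3,4-dimethoxy-5-methyl-5,6,7,8-tetrahydronaphthalene-2-carboxylic acid, via aryllithium 25 (not isolated)
Conditions: n-BuLi (2.5 equiv), TMEDA (2.5 equiv), Et2O, 0 → 23 °C; dry CO2, −78 → 0 °C; cold 0.5 M HCl to pH 3–4
Reagents that add atoms: carbon dioxide, O=C=O
Why: Directed ortho-metalation: the C6 methoxyl directs lithiation to C7, the only aromatic hydrogen ortho to an alkoxy group, and aryllithium 25 is carboxylated by CO2; the tertiary benzylic hydrogens at C1 and C4 are kinetically far less acidic, so no stereocentre is touched.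

Step 16
Reactants: 26 (5R,8S)-8-[(2S,6S)-1,7-bis(tert-butyldimethylsilyloxy)-6-methylheptan-2-yl]-3,4-dimethoxy-5-methyl-5,6,7,8-tetrahydronaphthalene-2-carboxylic acid
Product: 27 (5R,8S)-8-[(2S,6S)-1,7-dihydroxy-6-methylheptan-2-yl]-3,4-dihydroxy-5-methyl-5,6,7,8-tetrahydronaphthalene-2-carboxylic acid (target)
Conditions: BBr3 (8 equiv), CH2Cl2, −78 → 0 °C; then H2O/THF, 0 → 23 °C; argon, degassed solvents
Reagents that add atoms: none
Why: Lewis-acid ether cleavage: BBr3 converts both aryl methyl ethers (the C6 one assisted by the neighbouring carboxyl) into aryloxyboranes with loss of bromomethane and cleaves the silyl ethers to alkoxyboranes; hydrolysis frees the catechol, the acid and both alcohols, and the low temperature is meant to prevent substitution at C16 and C20.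

## Compound list

1 | 2,3-dimethoxyphenylboronic acid | COc1cccc(B(O)O)c1OC | starting material
2 | methyl (E)-but-2-enoate (methyl crotonate) | C/C=C/C(=O)OC | starting material
3 | methyl (3R)-3-(2,3-dimethoxyphenyl)butanoate | C[C@H](CC(=O)OC)c1cccc(OC)c1OC | intermediate
4 | lithium (4R)-4-(2,3-dimethoxyphenyl)pent-1-yn-1-olate (ynolate, not isolated) | C[C@H](CC#C[O-])c1cccc(OC)c1OC.[Li+] | intermediate
5 | ethyl (4R)-4-(2,3-dimethoxyphenyl)pentanoate | CCOC(=O)CC[C@@H](C)c1cccc(OC)c1OC | intermediate
6 | (4R)-4-(2,3-dimethoxyphenyl)pentanoic acid | OC(=O)CC[C@@H](C)c1cccc(OC)c1OC | intermediate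
7 | (4R)-5,6-dimethoxy-4-methyl-3,4-dihydronaphthalen-1(2H)-one | O=C1CC[C@@H](C)c2c1ccc(OC)c2OC | intermediate
8 | (4R)-5,6-dimethoxy-4-methyl-1,2,3,4-tetrahydronaphthalen-1-ol, both C1 epimers | OC1CC[C@@H](C)c2c1ccc(OC)c2OC | intermediate
9 | (4R)-5,6-dimethoxy-4-methyl-1,2,3,4-tetrahydronaphthalen-1-yl acetate, both C1 epimers | CC(=O)OC1CC[C@@H](C)c2c1ccc(OC)c2OC | intermediate
10 | 3-(benzyloxy)propanoic acid | OC(=O)CCOCc1ccccc1 | starting material
11 | (4S)-4-benzyloxazolidin-2-one | O=C1N[C@@H](Cc2ccccc2)CO1 | starting material
12 | 3-(benzyloxy)propanoic pivalic anhydride (not isolated) | CC(C)(C)C(=O)OC(=O)CCOCc1ccccc1 | intermediate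
13 | (4S)-4-benzyl-3-[3-(benzyloxy)propanoyl]oxazolidin-2-one | O=C(CCOCc1ccccc1)N1C(=O)OC[C@@H]1Cc1ccccc1 | intermediate
14 | trichlorotitanium (Z)-enolate of 13 (not isolated) | Cl[Ti](Cl)(Cl)O/C(=C\COCc1ccccc1)N1C(=O)OC[C@@H]1Cc1ccccc1 | intermediate
15 | (4S)-4-benzyl-3-{(2S)-3-(benzyloxy)-2-[(1S,4R)-5,6-dimethoxy-4-methyl-1,2,3,4-tetrahydronaphthalen-1-yl]propanoyl}oxazolidin-2-one | O=C([C@H](COCc1ccccc1)[C@@H]1CC[C@@H](C)c2c1ccc(OC)c2OC)N1C(=O)OC[C@@H]1Cc1ccccc1 | intermediate
16 | (2R)-3-(benzyloxy)-2-[(1S,4R)-5,6-dimethoxy-4-methyl-1,2,3,4-tetrahydronaphthalen-1-yl]propan-1-ol | OC[C@H](COCc1ccccc1)[C@@H]1CC[C@@H](C)c2c1ccc(OC)c2OC | intermediate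
17 | (2S)-3-(benzyloxy)-2-[(1S,4R)-5,6-dimethoxy-4-methyl-1,2,3,4-tetrahydronaphthalen-1-yl]propanal | O=C[C@H](COCc1ccccc1)[C@@H]1CC[C@@H](C)c2c1ccc(OC)c2OC | intermediate
18 | (1S,4R)-1-[(2R,3E)-1-(benzyloxy)-4-iodobut-3-en-2-yl]-5,6-dimethoxy-4-methyl-1,2,3,4-tetrahydronaphthalene | I/C=C/[C@H](COCc1ccccc1)[C@@H]1CC[C@@H](C)c2c1ccc(OC)c2OC | intermediate
19 | prop-2-en-1-ol (allyl alcohol) | C=CCO | starting material
20 | trimethylaluminium | C[Al](C)C | starting material
21 | [(2R)-3-(dimethylalumanyl)-2-methylpropoxy]dimethylalumane (alkylalane, not isolated) | C[C@H](CO[Al](C)C)C[Al](C)C | intermediate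
22 | (2S,4E,6S)-7-(benzyloxy)-6-[(1S,4R)-5,6-dimethoxy-4-methyl-1,2,3,4-tetrahydronaphthalen-1-yl]-2-methylhept-4-en-1-ol | C[C@H](CO)C/C=C/[C@H](COCc1ccccc1)[C@@H]1CC[C@@H](C)c2c1ccc(OC)c2OC | intermediate
23 | (2S,6S)-2-[(1S,4R)-5,6-dimethoxy-4-methyl-1,2,3,4-tetrahydronaphthalen-1-yl]-6-methylheptane-1,7-diol | C[C@H](CO)CCC[C@H](CO)[C@@H]1CC[C@@H](C)c2c1ccc(OC)c2OC | intermediate
24 | (1S,4R)-1-[(2S,6S)-1,7-bis(tert-butyldimethylsilyloxy)-6-methylheptan-2-yl]-5,6-dimethoxy-4-methyl-1,2,3,4-tetrahydronaphthalene | C[C@H](CO[Si](C)(C)C(C)(C)C)CCC[C@H](CO[Si](C)(C)C(C)(C)C)[C@@H]1CC[C@@H](C)c2c1ccc(OC)c2OC | intermediate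
25 | C7 aryllithium of 24 (not isolated) | C[C@H](CO[Si](C)(C)C(C)(C)C)CCC[C@H](CO[Si](C)(C)C(C)(C)C)[C@@H]1CC[C@@H](C)c2c1cc([Li])c(OC)c2OC | intermediate
26 | (5R,8S)-8-[(2S,6S)-1,7-bis(tert-butyldimethylsilyloxy)-6-methylheptan-2-yl]-3,4-dimethoxy-5-methyl-5,6,7,8-tetrahydronaphthalene-2-carboxylic acid | C[C@H](CO[Si](C)(C)C(C)(C)C)CCC[C@H](CO[Si](C)(C)C(C)(C)C)[C@@H]1CC[C@@H](C)c2c1cc(C(=O)O)c(OC)c2OC | intermediate
27 | (5R,8S)-8-[(2S,6S)-1,7-dihydroxy-6-methylheptan-2-yl]-3,4-dihydroxy-5-methyl-5,6,7,8-tetrahydronaphthalene-2-carboxylic acid | C[C@H](CO)CCC[C@H](CO)[C@@H]1CC[C@@H](C)c2c1cc(C(=O)O)c(O)c2O | target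

## Step count and least certain steps

Total: 16 steps. Longest linear sequence: 15 steps (steps 1–6 and 8–16; step 7 is a one-step side branch).

**Step 12 (key step).** The most likely failure is incomplete enantioface selection in the methylalumination. Because 18 is a single enantiomer, this would appear as a C15 epimer remote from every other centre and hard to remove. A second risk is slow transfer of the C14 alkyl group from aluminium through zinc to palladium, with methyl transfer or protodemetalation competing.
Fallback: start from 18 and take C15 from the chiral pool. The alkylzinc reagent from (R)-tert-butyl(3-iodo-2-methylpropoxy)dimethylsilane (three steps from methyl (R)-3-hydroxy-2-methylpropanoate; t-BuLi, ZnCl2) would be coupled with 18 using Pd(PPh3)4 in THF (Negishi coupling, the same C13–C14 bond). This should give the C16 silyl ether of 22, F1. Hydrogenation as in step 13 would give the C20 alcohol carrying the C16 silyl ether, F2. Silylation as in step 14 rejoins the route at 24.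

**Step 8.** The risks are poor facial discrimination at the planar C1 cation (the C4 methyl is the only control element), loss of benzyl alkoxide from the β-alkoxy enolate by elimination, and proton loss from the cation to a 1,2-dihydronaphthalene.
Fallback: start from 9 and set C1 and C11 in separate events. The titanium enolate of commercial (R)-3-acetyl-4-benzyloxazolidin-2-one (TiCl4, i-Pr2NEt) would be alkylated by the cation from 9 to give the (4R)-4-benzyl-3-{[(1S,4R)-5,6-dimethoxy-4-methyl-1,2,3,4-tetrahydronaphthalen-1-yl]acetyl}oxazolidin-2-one F3, where only the ring conformation has to control C1. A second titanium-enolate alkylation with benzyl chloromethyl ether, under auxiliary control and with no β-alkoxy enolate involved, would give the (4R)-auxiliary diastereomer of 15, F4. Reduction with LiBH4 rejoins the route at 16.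

**Step 2.** The carbenoid rearrangement may be incomplete, or butyllithium may add to the intermediate ketone enolate, lowering conversion to the homologated ester.
Fallback: start from 3 and use a stepwise homologation. LiAlH4 reduction would give (3R)-3-(2,3-dimethoxyphenyl)butan-1-ol F5. Appel bromination (CBr4, PPh3) would give 1-[(2R)-4-bromobutan-2-yl]-2,3-dimethoxybenzene F6. Grignard formation (Mg, THF) and carboxylation with CO2 rejoin the route at 6.

**Step 13.** The double bond may migrate on the metal surface toward C11 before it is saturated, which would epimerise C11.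
Fallback: start from 22 and reduce the alkene without a metal surface. Diimide (2-nitrobenzenesulfonylhydrazide, Et3N, CH2Cl2) would give the saturated C20 benzyl ether F7. Hydrogenolysis over Pd(OH)2/C, with no alkene left to isomerise, rejoins the route at 23.

**Step 16.** The primary alkoxyboron intermediates at C16 and C20 may be substituted by bromide, the flanked C5 methyl ether may be cleaved incompletely, and the liberated catechol may oxidise in air.
Fallback: start from 26 and change the hydroxyl protection so that no alkoxyboranes form. Desilylation with Bu4NF would give the dihydroxy dimethoxy acid F8. Ac2O/pyridine would give its diacetate F9. BBr3 at −78 → −20 °C would cleave only the aryl methyl ethers to the catechol acid diacetate F10. Degassed K2CO3/MeOH then gives 27.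

## Further compounds

F1 | step 12 | (1S,4R)-1-[(2S,3E,6S)-1-(benzyloxy)-7-(tert-butyldimethylsilyloxy)-6-methylhept-3-en-2-yl]-5,6-dimethoxy-4-methyl-1,2,3,4-tetrahydronaphthalene (C16 silyl ether of 22) | C[C@H](CO[Si](C)(C)C(C)(C)C)C/C=C/[C@H](COCc1ccccc1)[C@@H]1CC[C@@H](C)c2c1ccc(OC)c2OC
F2 | step 12 | (2S,6S)-7-(tert-butyldimethylsilyloxy)-2-[(1S,4R)-5,6-dimethoxy-4-methyl-1,2,3,4-tetrahydronaphthalen-1-yl]-6-methylheptan-1-ol | C[C@H](CO[Si](C)(C)C(C)(C)C)CCC[C@H](CO)[C@@H]1CC[C@@H](C)c2c1ccc(OC)c2OC
F3 | step 8 | (4R)-4-benzyl-3-{[(1S,4R)-5,6-dimethoxy-4-methyl-1,2,3,4-tetrahydronaphthalen-1-yl]acetyl}oxazolidin-2-one | O=C(C[C@@H]1CC[C@@H](C)c2c1ccc(OC)c2OC)N1C(=O)OC[C@H]1Cc1ccccc1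
F4 | step 8 | (4R)-4-benzyl-3-{(2S)-3-(benzyloxy)-2-[(1S,4R)-5,6-dimethoxy-4-methyl-1,2,3,4-tetrahydronaphthalen-1-yl]propanoyl}oxazolidin-2-one | O=C([C@H](COCc1ccccc1)[C@@H]1CC[C@@H](C)c2c1ccc(OC)c2OC)N1C(=O)OC[C@H]1Cc1ccccc1
F5 | step 2 | (3R)-3-(2,3-dimethoxyphenyl)butan-1-ol | C[C@H](CCO)c1cccc(OC)c1OC
F6 | step 2 | 1-[(2R)-4-bromobutan-2-yl]-2,3-dimethoxybenzene | C[C@H](CCBr)c1cccc(OC)c1OC
F7 | step 13 | (2S,6S)-7-(benzyloxy)-6-[(1S,4R)-5,6-dimethoxy-4-methyl-1,2,3,4-tetrahydronaphthalen-1-yl]-2-methylheptan-1-ol | C[C@H](CO)CCC[C@H](COCc1ccccc1)[C@@H]1CC[C@@H](C)c2c1ccc(OC)c2OC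
F8 | step 16 | (5R,8S)-8-[(2S,6S)-1,7-dihydroxy-6-methylheptan-2-yl]-3,4-dimethoxy-5-methyl-5,6,7,8-tetrahydronaphthalene-2-carboxylic acid | C[C@H](CO)CCC[C@H](CO)[C@@H]1CC[C@@H](C)c2c1cc(C(=O)O)c(OC)c2OC
F9 | step 16 | (5R,8S)-8-[(2S,6S)-1,7-diacetoxy-6-methylheptan-2-yl]-3,4-dimethoxy-5-methyl-5,6,7,8-tetrahydronaphthalene-2-carboxylic acid | C[C@H](COC(C)=O)CCC[C@H](COC(C)=O)[C@@H]1CC[C@@H](C)c2c1cc(C(=O)O)c(OC)c2OC
F10 | step 16 | (5R,8S)-8-[(2S,6S)-1,7-diacetoxy-6-methylheptan-2-yl]-3,4-dihydroxy-5-methyl-5,6,7,8-tetrahydronaphthalene-2-carboxylic acid | C[C@H](COC(C)=O)CCC[C@H](COC(C)=O)[C@@H]1CC[C@@H](C)c2c1cc(C(=O)O)c(O)c2O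
A1 | alternative 1 | methyl ester of the bis-silylated dimethyl ether of the target (methyl 5,6-dimethoxytetralin-7-carboxylate with the full bis-silyloxy side chain, target configuration at C1, C4, C11, C15) | C[C@H](CO[Si](C)(C)C(C)(C)C)CCC[C@H](CO[Si](C)(C)C(C)(C)C)[C@@H]1CC[C@@H](C)c2c1cc(C(=O)OC)c(OC)c2OC
A2 | alternative 1 | methyl 4,5-dimethoxy-2-oxo-2H-pyran-3-carboxylate carrying at pyrone C6 the C4–C1 tether with a terminal alkyne on C1 and the bis-silyloxy side chain (target configuration at C1, C4, C11, C15) | C[C@H](CO[Si](C)(C)C(C)(C)C)CCC[C@H](CO[Si](C)(C)C(C)(C)C)[C@@H](C#C)CC[C@@H](C)C1=C(OC)C(OC)=C(C(=O)OC)C(=O)O1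
A3 | alternative 2 | methyl cis-3-methyl-7-[(1S,4R)-5,6-dimethoxy-4-methyltetralin-1-yl]cyclohepta-1,4-diene-2-carboxylate (ester on C14; target configuration at C11 and C15) | C[C@@H]1C=C[C@H]([C@@H]2CC[C@@H](C)c3c2ccc(OC)c3OC)CC=C1C(=O)OC
A4 | alternative 2 | methyl 2-diazobut-3-enoate | C=CC(=[N+]=[N-])C(=O)OC
A5 | alternative 2 | (1S,4R)-5,6-dimethoxy-4-methyl-1-[(1E,3E)-penta-1,3-dien-1-yl]-1,2,3,4-tetrahydronaphthalene | C/C=C/C=C/[C@@H]1CC[C@@H](C)c2c1ccc(OC)c2OC
A6 | alternative 3 | methyl 4-[(1S,4R)-5,6-dimethoxy-4-methyltetralin-1-yl]-2-oxotetrahydrofuran-3-carboxylate (target configuration at C11; ester-bearing carbon unspecified) | COC(=O)C1C(=O)OC[C@@H]1[C@@H]2CC[C@@H](C)c3c2ccc(OC)c3OC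
A7 | alternative 3 | methyl 6-exo-[(3R)-3-(2,3-dimethoxyphenyl)butyl]-2-oxo-3-oxabicyclo[3.1.0]hexane-1-carboxylate (single enantiomer as drawn) | COC(=O)[C@@]12C(=O)OC[C@@H]1[C@H]2CC[C@@H](C)c1cccc(OC)c1OC
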